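**Retrosynthetic overview**
- Feature: in ring A, the oxygen-bearing carbons C5 (5-OH), C7 (7-OH) and C8a (ring oxygen O1) all lie ortho or para to C4a, which carries the C4 carbonyl. Each of these C–O bonds is therefore an SNAr site, and ring A is traced back to an electrophilic 2,4,6-trifluorobenzoyl unit.
- Late disconnections: the 3',4'-MOM ethers, then the 5,7-allyl ethers, then C5–O and C7–O back to the C–F bonds of a 5,7-difluoroflavone.
- Key disconnection: C3–C4 (enolate C-acylation) and O1–C8a (intramolecular fluoride displacement). This leads to 2,4,6-trifluorobenzoyl chloride and 1-[3,4-bis(methoxymethoxy)-5-prenylphenyl]ethanone.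
- Ring B ketone: the C5'–CH2 bond comes from Stille prenylation of a bromide made from acetovanillone by bromination, demethylation and MOM protection. The acetyl group is present from the start.
- Ring order: rings A and B are bought as arenes. Ring C is the only ring formed, in step 5.

Key step: step 5

Remark: the target has no stereocentre and its only alkene carries two identical methyl groups, so no configuration has to be set. The C7 fluoride (para to the carbonyl) is assumed to exchange before the C5 fluoride, which does not change the outcome. Prenyl means 3-methylbut-2-en-1-yl.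

**Step 1**
Reactants: 1 acetovanillone
Product: 2 1-(3-bromo-4-hydroxy-5-methoxyphenyl)ethanone
Conditions: Br2 (1.05 equiv), NaOAc, AcOH, rt
Reagents that add atoms: bromine, BrBr
Why: Electrophilic aromatic bromination, in which the free 4-OH directs to its only open ortho position (the para position carries the acetyl group) and the acetate buffer holds back acid-catalysed side-chain bromination.

**Step 2**
Reactants: 2 1-(3-bromo-4-hydroxy-5-methoxyphenyl)ethanone
Product: 3 1-(3-bromo-4,5-dihydroxyphenyl)ethanone
Conditions: BBr3 (3 equiv), CH2Cl2, −78 °C → rt; then H2O
Reagents that add atoms: none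
Why: Lewis-acid cleavage of an aryl methyl ether, in which BBr3 binds the methoxy oxygen and bromide removes the methyl group by SN2, while the ketone and the aryl bromide should be untouched at or below room temperature.

**Step 3**
Reactants: 3 1-(3-bromo-4,5-dihydroxyphenyl)ethanone
Product: 4 1-[3-bromo-4,5-bis(methoxymethoxy)phenyl]ethanone
Conditions: MOMCl (3 equiv), iPr2NEt (4 equiv), CH2Cl2, 0 °C → rt
Reagents that add atoms: chloromethyl methyl ether (MOMCl), COCCl
Why: Williamson-type O-alkylation of both phenols with the very reactive α-chloro ether gives acetals that withstand the amide base, carbonate and alkoxide used later.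

**Step 4**
Reactants: 4 1-[3-bromo-4,5-bis(methoxymethoxy)phenyl]ethanone; 5 tributyl(3-methylbut-2-en-1-yl)stannane
Product: 6 1-[3,4-bis(methoxymethoxy)-5-prenylphenyl]ethanone
Conditions: Pd(PPh3)4 (5 mol %), DMF, 100 °C
Reagents that add atoms: none
Why: Stille cross-coupling, in which zerovalent palladium inserts into the C–Br bond, the allylic stannane transmetalates, and reductive elimination from the less hindered primary terminus of the prenylpalladium species should give the linear prenyl arene, with the ketone and MOM groups inert under these neutral conditions.

**Step 5**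
Reactants: 6 1-[3,4-bis(methoxymethoxy)-5-prenylphenyl]ethanone; 7 2,4,6-trifluorobenzoyl chloride
Product: 10 5,7-difluoro-3',4'-bis(methoxymethoxy)-5'-prenylflavone, via lithium enolate 8 (not isolated), via 1,3-diketone 9 (not isolated)
Conditions: LiHMDS (2.2 equiv), THF, −78 °C; 7 (1.05 equiv), −78 → 0 °C; AcOH; evaporate; K2CO3 (3 equiv), DMF (0.05 M), 60–80 °C
Reagents that add atoms: none
Why: Claisen-type C-acylation of lithium enolate 8 by acid chloride 7 forms C3–C4, and the second equivalent of LiHMDS deprotonates the much more acidic diketone 9 as it appears, which shields it from further acylation and makes the C-acylated product the thermodynamic sink (any enol ester is itself an acyl donor and is consumed by remaining enolate). Once AcOH has broken the lithium chelate, K2CO3 in DMF gives the loosely paired potassium diketonate, whose oxygen on C2 adds to an ortho C–F carbon (the future C8a) to give a Meisenheimer anion delocalised into the C4 carbonyl and stabilised inductively by the other two fluorines, and loss of fluoride forms O1–C8a. Ring C is thus closed by a six-membered intramolecular addition–elimination (SNAr), the only closure open to the ambident anion, since attack through C3 would give a four-membered ring. The closest known reaction type is the cycloaracylation of ketone enolates and enamino esters with 2-fluorobenzoyl chlorides, which gives chromones, flavones and 4-quinolones. Site selectivity among three C–F bonds is needed: the two ortho fluorines are related by symmetry and lead to the same flavone, and the para fluorine cannot be reached from within the molecule, so dilution suffices to suppress its intermolecular displacement. No stereocentre is formed.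

**Step 6**
Reactants: 10 5,7-difluoro-3',4'-bis(methoxymethoxy)-5'-prenylflavone; 11 allyl alcohol
Product: 13 5,7-bis(allyloxy)-3',4'-bis(methoxymethoxy)-5'-prenylflavone, via 7-allyloxy-5-fluoroflavone 12 (not isolated)
Conditions: 11 (8 equiv), NaH (5 equiv), THF, 0 °C; then 10, DMF, rt → 70 °C, strictly anhydrous
Reagents that add atoms: none
Why: Twofold nucleophilic aromatic substitution (addition–elimination), in which C7–F (para) and C5–F (ortho) are both activated by the C4 carbonyl, the allyloxy group introduced first sits meta to the remaining C–F carbon and so places no charge on the Meisenheimer positions, and the excess free allyl alcohol tempers the basicity so that the MOM groups, the prenyl group and ring C should persist.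

**Step 7**
Reactants: 13 5,7-bis(allyloxy)-3',4'-bis(methoxymethoxy)-5'-prenylflavone
Product: 14 5,7-dihydroxy-3',4'-bis(methoxymethoxy)-5'-prenylflavone
Conditions: Pd(PPh3)4 (5 mol %), morpholine (10 equiv), THF, rt
Reagents that add atoms: none
Why: Tsuji–Trost-type deallylation, in which zerovalent palladium ionises both aryl allyl ethers to π-allylpalladium phenoxides and morpholine traps the allyl units irreversibly, while the C-bound prenyl group (no leaving group) and the MOM acetals are inert.

**Step 8**
Reactants: 14 5,7-dihydroxy-3',4'-bis(methoxymethoxy)-5'-prenylflavone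
Product: 15 uralenin
Conditions: HCl (ca. 1 M in MeOH), 40 °C, short contact, under argon
Reagents that add atoms: none
Why: Acid-catalysed acetal exchange (MOM solvolysis) with methanol frees the catechol, and dilute acid, mild warming and short contact are chosen because aryl MOM ethers cleave faster than the trisubstituted alkene is protonated, a process that would otherwise close a dimethylchroman ring onto 4'-OH.

**Compound list**
1 | acetovanillone (1-(4-hydroxy-3-methoxyphenyl)ethanone) | CC(=O)c1ccc(O)c(OC)c1 | starting material
2 | 1-(3-bromo-4-hydroxy-5-methoxyphenyl)ethanone | CC(=O)c1cc(Br)c(O)c(OC)c1 | intermediate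
3 | 1-(3-bromo-4,5-dihydroxyphenyl)ethanone | CC(=O)c1cc(O)c(O)c(Br)c1 | intermediate
4 | 1-[3-bromo-4,5-bis(methoxymethoxy)phenyl]ethanone | CC(=O)c1cc(Br)c(OCOC)c(OCOC)c1 | intermediate
5 | tributyl(3-methylbut-2-en-1-yl)stannane | CCCC[Sn](CCCC)(CCCC)CC=C(C)C | starting material
6 | 1-[3,4-bis(methoxymethoxy)-5-(3-methylbut-2-en-1-yl)phenyl]ethanone | CC(=O)c1cc(CC=C(C)C)c(OCOC)c(OCOC)c1 | intermediate
7 | 2,4,6-trifluorobenzoyl chloride | O=C(Cl)c1c(F)cc(F)cc1F | starting material
8 | lithium enolate of 6 (not isolated) | [Li+].C=C([O-])c1cc(CC=C(C)C)c(OCOC)c(OCOC)c1 | intermediate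
9 | 1-[3,4-bis(methoxymethoxy)-5-prenylphenyl]-3-(2,4,6-trifluorophenyl)propane-1,3-dione (not isolated) | CC(C)=CCc1cc(C(=O)CC(=O)c2c(F)cc(F)cc2F)cc(OCOC)c1OCOC | intermediate
10 | 5,7-difluoro-3',4'-bis(methoxymethoxy)-5'-prenylflavone | CC(C)=CCc1cc(-c2cc(=O)c3c(F)cc(F)cc3o2)cc(OCOC)c1OCOC | intermediate
11 | allyl alcohol | C=CCO | starting material
12 | 7-allyloxy-5-fluoro-3',4'-bis(methoxymethoxy)-5'-prenylflavone (not isolated) | CC(C)=CCc1cc(-c2cc(=O)c3c(F)cc(OCC=C)cc3o2)cc(OCOC)c1OCOC | intermediate
13 | 5,7-bis(allyloxy)-3',4'-bis(methoxymethoxy)-5'-prenylflavone | CC(C)=CCc1cc(-c2cc(=O)c3c(OCC=C)cc(OCC=C)cc3o2)cc(OCOC)c1OCOC | intermediate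
14 | 5,7-dihydroxy-3',4'-bis(methoxymethoxy)-5'-prenylflavone | CC(C)=CCc1cc(-c2cc(=O)c3c(O)cc(O)cc3o2)cc(OCOC)c1OCOC | intermediate
15 | uralenin (5,7,3',4'-tetrahydroxy-5'-prenylflavone) | CC(C)=CCc1cc(-c2cc(=O)c3c(O)cc(O)cc3o2)cc(O)c1O | target

**Total step count:** 8
**Longest linear sequence:** 8 steps (1 → 15)

**Steps most likely to fail**

1. **Step 6.** The exchange at C5 may stall after the fast exchange at C7, because the 7-allyloxy group feeds electron density through C4a into the C4 carbonyl. The long heating with excess alkoxide that is then needed carries three dangers: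
   - reversible alkoxide addition at C2, which opens ring C to a phenoxide that resists substitution;
   - capture of traces of hydroxide;
   - base-induced migration of the allyl and prenyl double bonds.

   The fallback sets out from 10. The exchange is limited to C7 with one equivalent of sodium allyl oxide in THF–DMF at 0 °C to room temperature, and 12 is isolated. The remaining C5 fluoride is then replaced with a hydroxide surrogate, 2-(methylsulfonyl)ethanol and NaH in DMF. The first-formed 5-[2-(methylsulfonyl)ethoxy] ether F1 loses methyl vinyl sulfone by E1cB elimination in the flask. This gives the chelated phenoxide of 7-allyloxy-5-hydroxy-3',4'-bis(methoxymethoxy)-5'-prenylflavone F2, whose charge shields ring C from further base. Deallylation of F2 with Pd(PPh3)4 and morpholine gives 14, where the route is rejoined.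

2. **Step 5.** Three processes would lower the conversion to the diketone: O-acylation of the enolate, consumption of the acid chloride by the excess amide base, and a second acylation of the diketonate. Early fluoride displacement by nitrogen or carbon nucleophiles is a further drain. The fallback sets out from 6 and makes the same C3–C4 bond at the alcohol oxidation level. The lithium enolate (one equivalent of LiHMDS, THF, −78 °C) is added to 2,4,6-trifluorobenzaldehyde in an aldol addition, which can only take place at carbon, and gives the racemic β-hydroxy ketone F3. Oxidation of F3 with IBX in hot ethyl acetate gives diketone 9, where the route is rejoined. Closure with K2CO3 in DMF then leads to 10 as in step 5.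

3. **Step 4.** Allyl transposition during transfer from tin to palladium, with coupling at the tertiary terminus, may erode the linear selectivity. Oxidative addition next to the ortho MOM ether may be slow, and the stannane may be lost by protodestannylation or homocoupling. The fallback sets out from 4. Suzuki–Miyaura allylation with allylboronic acid pinacol ester (Pd(PPh3)4, CsF, THF, reflux), in which both allyl termini are alike, gives 1-[3-allyl-4,5-bis(methoxymethoxy)phenyl]ethanone F4. Cross-metathesis of F4 with excess 2-methyl-2-butene (second-generation Grubbs catalyst, CH2Cl2, 40 °C) turns the allyl group into the prenyl group and gives 6, where the route is rejoined.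

**Further compounds**
F1 | step 6 | 7-allyloxy-5-[2-(methylsulfonyl)ethoxy]-3',4'-bis(methoxymethoxy)-5'-prenylflavone | CC(C)=CCc1cc(-c2cc(=O)c3c(OCCS(C)(=O)=O)cc(OCC=C)cc3o2)cc(OCOC)c1OCOC
F2 | step 6 | 7-allyloxy-5-hydroxy-3',4'-bis(methoxymethoxy)-5'-prenylflavone | CC(C)=CCc1cc(-c2cc(=O)c3c(O)cc(OCC=C)cc3o2)cc(OCOC)c1OCOC
F3 | step 5 | 1-[3,4-bis(methoxymethoxy)-5-prenylphenyl]-3-hydroxy-3-(2,4,6-trifluorophenyl)propan-1-one (racemic) | CC(C)=CCc1cc(C(=O)CC(O)c2c(F)cc(F)cc2F)cc(OCOC)c1OCOC
F4 | step 4 | 1-[3-allyl-4,5-bis(methoxymethoxy)phenyl]ethanone | CC(=O)c1cc(CC=C)c(OCOC)c(OCOC)c1
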